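**Retrosynthetic overview**
1. The target comes from global O-demethylation of a nonamethyl ether whose only free phenol sits on ring C.
2. Key disconnection: the ring C–ring D biaryl bond, made last. The ring C phenol is oxidised by trivalent iodine to a phenoxenium (α-keto cation, enolonium-type) species, and 1,3,5-trimethoxybenzene attacks its ortho carbon, so two normally nucleophilic arene carbons are joined.
3. The A–O–B–O–C phenol comes from a desymmetrising mono-O-arylation (ring A) of the symmetric bisphenol 4,4'-oxybis(3,5-dimethoxyphenol).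
4. The bisphenol comes from a twofold Baeyer–Villiger oxidation of the symmetric dialdehyde, itself made by Ullmann coupling of syringaldehyde with 4-bromo-3,5-dimethoxybenzaldehyde.
5. No ring is constructed; all four benzene rings are bought and joined in the order B–O–C, then A–O–B, then C–D.

Assumption: the target has no stereocentre and no stable chiral axis (ring D is symmetric about the biaryl bond), so it is one achiral compound and no stereocontrol is needed.

**Step 1**
Reactants: 1 syringaldehyde (4-hydroxy-3,5-dimethoxybenzaldehyde); 2 4-bromo-3,5-dimethoxybenzaldehyde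
Product: 3 symmetric dialdehyde 4,4'-oxybis(3,5-dimethoxybenzaldehyde)
Conditions: CuI (20 mol%), picolinic acid (40 mol%), K3PO4 (2 equiv), DMSO, 110 °C, Ar
Reagents that add atoms: none
Why: Ullmann diaryl ether synthesis with monovalent copper and picolinate, in which the C–Br bond of 2 is activated by its para-formyl group; the tetra-ortho-substituted ether forms slowly from the weakly nucleophilic phenoxide of 1, which is tolerable because the step is first and both partners are cheap, and no stereocentre is formed.

**Step 2**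
Reactants: 3 4,4'-oxybis(3,5-dimethoxybenzaldehyde)
Product: 5 symmetric bisphenol 4,4'-oxybis(3,5-dimethoxyphenol), via bis-formate 4 (not isolated)
Conditions: mCPBA (2.5 equiv), CH2Cl2, 0 °C to rt; then K2CO3 (cat.), MeOH, rt
Reagents that add atoms: mCPBA (3-chloroperoxybenzoic acid), O=C(OO)c1cccc(Cl)c1
Why: Twofold Baeyer–Villiger (Dakin-type) oxidation, in which the electron-rich 4-aryloxy-3,5-dimethoxyphenyl group migrates in preference to hydride, followed by methanolysis of the two aryl formates; the hindered diaryl ether is inert to peracid and carbonate.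

**Step 3**
Reactants: 5 4,4'-oxybis(3,5-dimethoxyphenol) (3 equiv, excess recovered); 6 1-bromo-3,5-dimethoxybenzene (1 equiv)
Product: 7 4-[4-(3,5-dimethoxyphenoxy)-2,6-dimethoxyphenoxy]-3,5-dimethoxyphenol
Conditions: CuI (10 mol%), N,N-dimethylglycine (30 mol%), Cs2CO3 (2 equiv), 1,4-dioxane, 90 °C, Ar
Reagents that add atoms: none
Why: Ullmann ether synthesis (amino-acid-promoted) on one of two equivalent, unhindered phenols; the threefold excess of 5 suppresses double arylation, so the symmetry is broken in the same operation that installs ring A and the remaining phenol becomes the ring C handle.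

**Step 4**
Reactants: 7 4-[4-(3,5-dimethoxyphenoxy)-2,6-dimethoxyphenoxy]-3,5-dimethoxyphenol; 8 1,3,5-trimethoxybenzene (5 equiv)
Product: 11 4-[4-(3,5-dimethoxyphenoxy)-2,6-dimethoxyphenoxy]-3,5-dimethoxy-2-(2,4,6-trimethoxyphenyl)phenol, via aryloxy(acetoxy)phenyliodane 9 (not isolated), via aryloxy-oxocarbenium ion 10 (not isolated)
Conditions: PhI(OAc)2 (1.05 equiv, slow addition), HFIP, −20 to 0 °C
Reagents that add atoms: none
Why: Proposed new method: PhI(OAc)2 exchanges a ligand with the only free phenol to give 9, which loses PhI and acetate in ionising, non-nucleophilic HFIP to give the para-aryloxy-stabilised phenoxenium ion 10, an α-keto cation (enolonium) equivalent whose ortho carbon is now electrophilic; excess 8 attacks one of the two equivalent ortho positions (the para carbon is blocked and flanked by two methoxy groups) and tautomerisation restores the phenol, the closest known reaction types being the acid-promoted arylation of quinone monoacetals and the hypervalent-iodine oxidative phenol–arene cross-coupling in fluoroalcohols.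

**Step 5**
Reactants: 11 4-[4-(3,5-dimethoxyphenoxy)-2,6-dimethoxyphenoxy]-3,5-dimethoxy-2-(2,4,6-trimethoxyphenyl)phenol
Product: 12 3-[4-(3,5-dihydroxyphenoxy)-2,6-dihydroxyphenoxy]biphenyl-2,2',4,4',6,6'-hexol (target, CNP0308688.0)
Conditions: BBr3 (20 equiv), CH2Cl2, −78 °C to rt; then H2O
Reagents that add atoms: none
Why: Exhaustive Lewis-acid ether cleavage, in which BBr3 removes all nine aryl methyl groups by bromide attack at methyl while the diaryl ether and biaryl bonds, which offer no sp3 carbon, are untouched; the product has no stereocentre.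

**Compound list**
1 | syringaldehyde (4-hydroxy-3,5-dimethoxybenzaldehyde) | COc1cc(C=O)cc(OC)c1O | starting material
2 | 4-bromo-3,5-dimethoxybenzaldehyde | COc1cc(C=O)cc(OC)c1Br | starting material
3 | 4,4'-oxybis(3,5-dimethoxybenzaldehyde) | COc1cc(C=O)cc(OC)c1Oc1c(OC)cc(C=O)cc1OC | intermediate
4 | oxybis(3,5-dimethoxy-4,1-phenylene) diformate | COc1cc(OC=O)cc(OC)c1Oc1c(OC)cc(OC=O)cc1OC | intermediate
5 | 4,4'-oxybis(3,5-dimethoxyphenol) | COc1cc(O)cc(OC)c1Oc1c(OC)cc(O)cc1OC | intermediate
6 | 1-bromo-3,5-dimethoxybenzene | COc1cc(Br)cc(OC)c1 | starting material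
7 | 4-[4-(3,5-dimethoxyphenoxy)-2,6-dimethoxyphenoxy]-3,5-dimethoxyphenol | COc1cc(OC)cc(Oc2cc(OC)c(Oc3c(OC)cc(O)cc3OC)c(OC)c2)c1 | intermediate
8 | 1,3,5-trimethoxybenzene | COc1cc(OC)cc(OC)c1 | starting material
9 | acetoxy(phenyl)iodane aryloxide of 7 (trivalent iodine, O-bound to the ring C phenol oxygen) | CC(=O)OI(c1ccccc1)Oc1cc(OC)c(Oc2c(OC)cc(Oc3cc(OC)cc(OC)c3)cc2OC)c(OC)c1 | intermediate
10 | phenoxenium ion of 7, drawn as its 4-aryloxy-oxocarbenium (quinone-type) form, acetate salt | COC1=CC(=O)C=C(OC)C1=[O+]c1c(OC)cc(Oc2cc(OC)cc(OC)c2)cc1OC.CC(=O)[O-] | intermediate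
11 | 4-[4-(3,5-dimethoxyphenoxy)-2,6-dimethoxyphenoxy]-3,5-dimethoxy-2-(2,4,6-trimethoxyphenyl)phenol | COc1cc(OC)cc(Oc2cc(OC)c(Oc3c(OC)cc(O)c(-c4c(OC)cc(OC)cc4OC)c3OC)c(OC)c2)c1 | intermediate
12 | 3-[4-(3,5-dihydroxyphenoxy)-2,6-dihydroxyphenoxy]biphenyl-2,2',4,4',6,6'-hexol | Oc1cc(O)cc(Oc2cc(O)c(Oc3c(O)cc(O)c(-c4c(O)cc(O)cc4O)c3O)c(O)c2)c1 | target

**Step count and risks**
Total steps: 5. Longest linear sequence: 5 (from 1 or 2 to 12).

Most likely to fail, in order of risk:

Step 4 (key C–C bond). The risks are over-oxidation of the more electron-rich product 11, loss of the A–B aryloxy group as a quinone if water is present, and capture of 10 by other arenes. The fallback reverses the roles of the two rings while keeping the phenol intact. It sets out from 8: direct plumbation with Pb(OAc)4 (CHCl3, rt) gives 2,4,6-trimethoxyphenyllead triacetate F1, a tetravalent-lead aryl cation equivalent. F1 arylates phenol 7 at the carbon ortho to the hydroxyl (pyridine, CHCl3, 60 °C; Pinhey arylation by ligand coupling on an aryloxy-lead intermediate) and comes back to the route at 11.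

Step 1 (tetra-ortho-substituted ether from a weakly nucleophilic phenoxide). The fallback replaces copper catalysis with metal-free aryl transfer from trivalent iodine. It sets out from 2: aromatic Finkelstein exchange (NaI, CuI, trans-N,N'-dimethylcyclohexane-1,2-diamine, dioxane, 110 °C) gives 4-iodo-3,5-dimethoxybenzaldehyde F2. One-pot oxidation (mCPBA, TsOH·H2O, MeCN) and capture by 8 gives (4-formyl-2,6-dimethoxyphenyl)(2,4,6-trimethoxyphenyl)iodonium tosylate F3. The phenoxide of 1 (t-BuOK, THF, rt to 40 °C) takes the less electron-rich formyl-bearing aryl group, expelling the trimethoxyphenyl group as its iodide, and the sequence comes back to the route at 3.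

Step 3 (statistical mono-arylation of a symmetric bisphenol). The fallback differentiates the two ends one stage earlier, so the arylation can be driven to completion. It sets out from 3: Baeyer–Villiger oxidation with 1.0 equiv mCPBA gives 4-(4-formyl-2,6-dimethoxyphenoxy)-3,5-dimethoxyphenyl formate F4. Methanolysis (K2CO3, MeOH) gives 4-(4-hydroxy-2,6-dimethoxyphenoxy)-3,5-dimethoxybenzaldehyde F5, which is separable from 3 and 5 by acidity and keeps the second formyl group as a latent hydroxyl. Ullmann coupling of F5 with 6 (1.2 equiv; CuI, N,N-dimethylglycine, Cs2CO3, dioxane, 90 °C) gives 4-[4-(3,5-dimethoxyphenoxy)-2,6-dimethoxyphenoxy]-3,5-dimethoxybenzaldehyde F6. A second Baeyer–Villiger oxidation gives 4-[4-(3,5-dimethoxyphenoxy)-2,6-dimethoxyphenoxy]-3,5-dimethoxyphenyl formate F7, and methanolysis comes back to the route at 7.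

**Further compounds**
F1 | step 4 | 2,4,6-trimethoxyphenyllead triacetate | COc1cc(OC)c([Pb](OC(C)=O)(OC(C)=O)OC(C)=O)c(OC)c1
F2 | step 1 | 4-iodo-3,5-dimethoxybenzaldehyde | COc1cc(C=O)cc(OC)c1I
F3 | step 1 | (4-formyl-2,6-dimethoxyphenyl)(2,4,6-trimethoxyphenyl)iodonium tosylate | COc1cc(C=O)cc(OC)c1[I+]c1c(OC)cc(OC)cc1OC.Cc1ccc(S(=O)(=O)[O-])cc1
F4 | step 3 | 4-(4-formyl-2,6-dimethoxyphenoxy)-3,5-dimethoxyphenyl formate | COc1cc(OC=O)cc(OC)c1Oc1c(OC)cc(C=O)cc1OC
F5 | step 3 | 4-(4-hydroxy-2,6-dimethoxyphenoxy)-3,5-dimethoxybenzaldehyde | COc1cc(O)cc(OC)c1Oc1c(OC)cc(C=O)cc1OC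
F6 | step 3 | 4-[4-(3,5-dimethoxyphenoxy)-2,6-dimethoxyphenoxy]-3,5-dimethoxybenzaldehyde | COc1cc(OC)cc(Oc2cc(OC)c(Oc3c(OC)cc(C=O)cc3OC)c(OC)c2)c1
F7 | step 3 | 4-[4-(3,5-dimethoxyphenoxy)-2,6-dimethoxyphenoxy]-3,5-dimethoxyphenyl formate | COc1cc(OC)cc(Oc2cc(OC)c(Oc3c(OC)cc(OC=O)cc3OC)c(OC)c2)c1
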